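The pyran ring of the 1H-isochromene is disconnected at C1–O2 and C3=C4. Its enol ether carbon C3 carries O2 and the aroyl carbonyl, so O2–C3–C(=O)Ar is read as an arylglyoxylic acid whose ester carbonyl is olefinated. C1 and C4 are the equivalent benzylic carbons of a symmetrical 4,5-dimethoxy-o-xylylene unit. In the key step the glyoxylate carboxylate alkylates a [2-(bromomethyl)benzyl]phosphonium salt (C1–O2), and the ylide then olefinates the new ester carbonyl intramolecularly (C3=C4), giving the target directly. The precursors are the mono-phosphonium salt of 4,5-bis(bromomethyl)veratrole and 2-(2,4-dimethoxyphenyl)-2-oxoacetic acid.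

Key step: step 4

Remark: the target has no stereocentre, and its only stereo-element, the C3=C4 double bond, is fixed by the six-membered ring. Ring A is the 2,4-dimethoxyphenyl ring, ring B the benzo ring, ring C the pyran ring (C1, O2, C3, C4, C4a, C8a).

Step 1
Reactants: 1 veratrole (1,2-dimethoxybenzene)
Product: 3 1,2-bis(bromomethyl)-4,5-dimethoxybenzene, via 4-(bromomethyl)-1,2-dimethoxybenzene 2 (not isolated)
Conditions: (CH2O)n, 33% HBr in AcOH, rt → 45 °C
Reagents that add atoms: paraformaldehyde (as formaldehyde, C=O); hydrogen bromide (Br)
Why: Twofold Blanc-type bromomethylation (electrophilic aromatic substitution by protonated formaldehyde, then benzylic alcohol to bromide with HBr); each methoxy group directs para, so the CH2Br groups enter at C4 and C5, and the sparingly soluble dibromide should crystallise before it benzylates further.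

Step 2
Reactants: 3 1,2-bis(bromomethyl)-4,5-dimethoxybenzene
Product: 4 [2-(bromomethyl)-4,5-dimethoxybenzyl]triphenylphosphonium bromide
Conditions: PPh3 (0.95 equiv, slow addition), toluene, rt → 50 °C; filter the salt
Reagents that add atoms: triphenylphosphine (c1ccc(cc1)P(c1ccccc1)c1ccccc1)
Why: SN2 quaternisation of the phosphine (phosphonium salt formation); the mono-salt should precipitate from toluene, and its remaining CH2Br is flanked by the bulky phosphonium group, which holds the reaction at mono-substitution.

Step 3
Reactants: 5 1-(2,4-dimethoxyphenyl)ethanone (2',4'-dimethoxyacetophenone)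
Product: 7 2-(2,4-dimethoxyphenyl)-2-oxoacetic acid, via (2,4-dimethoxyphenyl)glyoxal 6 (not isolated)
Conditions: SeO2 (2 equiv), pyridine, 100 °C; filter off Se; aq. HCl
Reagents that add atoms: selenium dioxide (O=[Se]=O)
Why: Riley oxidation: SeO2 oxidises the only enolisable position, the methyl group, to the glyoxal, and in pyridine this is carried on to the α-keto acid, which is held as its pyridinium salt.

Step 4
Reactants: 4 [2-(bromomethyl)-4,5-dimethoxybenzyl]triphenylphosphonium bromide; 7 2-(2,4-dimethoxyphenyl)-2-oxoacetic acid
Product: 11 (2,4-dimethoxyphenyl)(6,7-dimethoxy-1H-isochromen-3-yl)methanone, via potassium 2-(2,4-dimethoxyphenyl)-2-oxoacetate 8 (not isolated), via phosphonium keto ester bromide 9 (not isolated), via phosphonium ylide 10 (not isolated)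
Conditions: 7, K2CO3 (1.3 equiv), 4 Å MS, DMF, argon, rt; add 4, rt; then 90 °C
Reagents that add atoms: none
Why: Carboxylate 8 displaces the benzylic bromide of 4 (SN2, C1–O2 bond) to give ester 9, and on heating carbonate/bicarbonate deprotonates the P–CH2 group to the semi-stabilised ylide 10, whose carbon adds to the neighbouring ester carbonyl to give an oxaphosphetane that collapses with loss of Ph3P=O (C3=C4 bond). The closest known reaction type is the intramolecular Wittig olefination of ester carbonyls by ortho-acyloxy-substituted benzyl phosphonium ylides, the established route to benzofurans and related benzo-fused cyclic enol ethers, preceded here in the same flask by a carboxylate alkylation. Ring C closes in a 6-exo-trig mode, the ylide carbon attacking the ester C=O whose oxygen stays outside the forming ring. No stereocentre is created, and the geometry of the new double bond is fixed by the six-membered ring. The step needs chemoselectivity for the ester carbonyl over the aryl ketone carbonyl: attack on the ketone would demand a seven-membered closure through the disfavoured E conformer of the ester, and that ketone is deactivated and shielded by the ortho and para methoxy groups of ring A, whereas the ester carbonyl is activated by the adjacent keto group. The order of events is secured by forming the ester at room temperature, where the ylide is not yet generated, and only then heating.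

Compound list
1 | veratrole (1,2-dimethoxybenzene) | COc1ccccc1OC | starting material
2 | 4-(bromomethyl)-1,2-dimethoxybenzene (not isolated) | COc1ccc(CBr)cc1OC | intermediate
3 | 1,2-bis(bromomethyl)-4,5-dimethoxybenzene | COc1cc(CBr)c(CBr)cc1OC | intermediate
4 | [2-(bromomethyl)-4,5-dimethoxybenzyl]triphenylphosphonium bromide | COc1cc(CBr)c(C[P+](c2ccccc2)(c2ccccc2)c2ccccc2)cc1OC.[Br-] | intermediate
5 | 1-(2,4-dimethoxyphenyl)ethanone | COc1ccc(C(C)=O)c(OC)c1 | starting material
6 | (2,4-dimethoxyphenyl)glyoxal, 2-(2,4-dimethoxyphenyl)-2-oxoacetaldehyde (not isolated) | COc1ccc(C(=O)C=O)c(OC)c1 | intermediate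
7 | 2-(2,4-dimethoxyphenyl)-2-oxoacetic acid | COc1ccc(C(=O)C(=O)O)c(OC)c1 | intermediate
8 | potassium 2-(2,4-dimethoxyphenyl)-2-oxoacetate (not isolated) | COc1ccc(C(=O)C(=O)[O-])c(OC)c1.[K+] | intermediate
9 | {2-[({2-(2,4-dimethoxyphenyl)-2-oxoacetyl}oxy)methyl]-4,5-dimethoxybenzyl}triphenylphosphonium bromide (not isolated) | COc1ccc(C(=O)C(=O)OCc2cc(OC)c(OC)cc2C[P+](c2ccccc2)(c2ccccc2)c2ccccc2)c(OC)c1.[Br-] | intermediate
10 | 4,5-dimethoxy-2-[(triphenyl-λ5-phosphanylidene)methyl]benzyl 2-(2,4-dimethoxyphenyl)-2-oxoacetate, the ylide of 9 (not isolated) | COc1ccc(C(=O)C(=O)OCc2cc(OC)c(OC)cc2C=P(c2ccccc2)(c2ccccc2)c2ccccc2)c(OC)c1 | intermediate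
11 | (2,4-dimethoxyphenyl)(6,7-dimethoxy-1H-isochromen-3-yl)methanone | COc1ccc(C(=O)C2=Cc3cc(OC)c(OC)cc3CO2)c(OC)c1 | target

Total step count: 4. Longest linear sequence: 3 steps (steps 1, 2 and 4); step 3 is the one-step side branch.

Steps most likely to fail

Step 4. The ylide may add to the aryl ketone carbonyl instead of the ester carbonyl, or the activated keto ester may be cleaved by adventitious hydroxide before olefination. The fallback sets out from 4 and returns at 11; it removes the ketone from the olefination and introduces ring A afterwards. Salt 4 would be alkylated with commercial potassium methyl oxalate (DMF, rt) to {4,5-dimethoxy-2-[(2-methoxy-2-oxoacetoxy)methyl]benzyl}triphenylphosphonium bromide F1 (not isolated). K2CO3 at 90 °C should then close it by the same ester olefination, now with only ester carbonyls present and the six-membered closure favoured, to methyl 6,7-dimethoxy-1H-isochromene-3-carboxylate F2. MeNH(OMe)·HCl with i-PrMgCl (THF, −20 °C) should convert F2 into the Weinreb amide N,6,7-trimethoxy-N-methyl-1H-isochromene-3-carboxamide F3. Commercial 2,4-dimethoxyphenylmagnesium bromide (THF, 0 °C) should add once to F3 and give 11 after mild acidic work-up.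

Step 2. Quaternisation may run on to the bis-phosphonium salt, or the mono-salt may not separate cleanly from it. The fallback sets out from 3 and returns at 4; it differentiates the two benzylic carbons by construction instead of by stoichiometry. Dibromide 3 would be closed to 5,6-dimethoxy-1,3-dihydroisobenzofuran F4 (K2CO3, dioxane/H2O, reflux; hydrolysis of one bromide, then 5-exo-tet Williamson closure). Ring opening of F4 with Ph3P·HBr (MeCN, reflux) should give [2-(hydroxymethyl)-4,5-dimethoxybenzyl]triphenylphosphonium bromide F5. PBr3 (CH2Cl2, 0 °C) should then convert the hydroxyl group of F5 into the bromide, giving 4.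

Step 3. The oxidation may stall at the glyoxal, or run on with decarboxylation to the benzoic acid in hot pyridine. The fallback sets out from 5 and returns at 7; it splits the oxidation into two chemoselective stages. Kornblum-type oxidation of 5 (I2, DMSO, 100 °C) should give glyoxal 6, isolated after aqueous work-up as its hydrate 2,2-dihydroxy-1-(2,4-dimethoxyphenyl)ethanone F6. Pinnick oxidation of F6 (NaClO2, NaH2PO4, 2-methyl-2-butene, t-BuOH/H2O, rt) should then give 7.

Further compounds
F1 | step 4 | {4,5-dimethoxy-2-[(2-methoxy-2-oxoacetoxy)methyl]benzyl}triphenylphosphonium bromide | COC(=O)C(=O)OCc1cc(OC)c(OC)cc1C[P+](c1ccccc1)(c1ccccc1)c1ccccc1.[Br-]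
F2 | step 4 | methyl 6,7-dimethoxy-1H-isochromene-3-carboxylate | COC(=O)C1=Cc2cc(OC)c(OC)cc2CO1
F3 | step 4 | N,6,7-trimethoxy-N-methyl-1H-isochromene-3-carboxamide | CON(C)C(=O)C1=Cc2cc(OC)c(OC)cc2CO1
F4 | step 2 | 5,6-dimethoxy-1,3-dihydroisobenzofuran | COc1cc2c(cc1OC)COC2
F5 | step 2 | [2-(hydroxymethyl)-4,5-dimethoxybenzyl]triphenylphosphonium bromide | COc1cc(CO)c(C[P+](c2ccccc2)(c2ccccc2)c2ccccc2)cc1OC.[Br-]
F6 | step 3 | 2,2-dihydroxy-1-(2,4-dimethoxyphenyl)ethanone | COc1ccc(C(=O)C(O)O)c(OC)c1
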